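## The problem

Isochromene numbering is used: O2, C1 (OCH2), C3, C4, C4a, C5, C6 (C=O), C7, C8, C8a; side chain C1'–C7' with methyls on C3' and C5'. The configuration read from the SMILES is 7S, 8R, 8aS, 3'R, 4'S, 5'R.

Ring A (C4a, C5, C6, C7, C8, C8a; a cyclohex-2-enone) is fused through C4a–C8a to ring B (O2, C1, C3, C4, C4a, C8a; a dihydropyran). The chain O2–C3=C4–C4a=C5–C6=O, extended by the E-C1'=C2' alkene, is a cross-conjugated, doubly vinylogous ester. Ring A carries three contiguous stereocentres: the C7 methyl, the C8 hydroxyl and C1 lie on one face and the C7 hydroxyl on the other (trans 7,8-diol, cis C8–O/C8a–C1). The side chain carries a second triad (C3' tertiary allylic carbinol, C4', C5') with an anti C3'/C4' diol. The two triads are too far apart to control each other, so each needs its own source of chirality and the halves must be joined late. Within each triad, 1,2-induction is available: the C8 (or C4') oxygen can chelate and direct addition to a neighbouring ketone.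

The molecule is fragile. Ring A is a hydrated C-methylresorcinol: C8a–H is vinylogously acidic and has a β-hydroxyl on C8, so base or strong acid can cause loss of water and dienone–phenol aromatisation. Acid also threatens the enol ether and the C3' carbinol. Any intermediate with a carbonyl at C4a makes C8a epimerisable next to two β-leaving groups (C8–O, C1–O).

The feature the plan exploits is that C3–C4–C4a–C5–C6 is a masked 1,5-diketone (C3 and C6), with C4a β to C3 and C5 α to C6. Because C7 is fully substituted and the C3 acyl group is alkenyl, an acyclic C6 methyl ketone / C3 ynone has one enolisable position (C5) and one acceptor carbon (C4a) that can meet in a six-membered ring. C8a stays a non-acidic propargylic centre until ring A exists.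

## Retrosynthesis

O2–C3. Ring B of 25 is the cyclic enol ether of a δ-hydroxy ketone. Cutting O2–C3 (rather than O2–C1, which would need a leaving group at C1) returns a primary alcohol at C1 and a C3 ketone: pentaol diketone 24, and its silyl-protected form 23. The precursor has one ring less and no acid-labile enol ether. The forward step must condense C1–OH with the C3 carbonyl; C7–OH and C8–OH could only give bridged rings.

C4a–C5 (key). In 23 the unit C3(=O)–C4H2–C4a=C5–C6(=O) is the Michael adduct of a C6 methyl ketone enolate (C5) and a C3 alkynone (β-carbon C4a). Cutting C4a–C5 opens ring A to the acyclic keto-ynone 22. The neighbouring cuts are worse: C4–C4a (cross-coupling) needs ring A preformed with a carbonyl at C4a, and C4a–C8a would leave C8a to be set during ring closure. 22 has no ring and carries all six stereocentres at positions that cannot epimerise. The forward reaction must form the C–C bond, not a C–O bond, in a 6-exo-dig closure.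

C3–C4. 22 is cut at the acyl–alkynyl bond into Weinreb amide 8 (C3, C1'–C7') and terminal alkyne 19 (C1, C4–C8a). In 19 the methyl ketone is masked as a 1-ethoxyvinyl ether so that the acetylide can be made. This cut gives two halves of three stereocentres each; the acidic work-up must release ynone and methyl ketone together.

C6–C7. The tertiary carbinol C7 of 19 (via 18 and 17) is cut from its acyl carbon: α-hydroxy methyl ketone 16 plus a 1-ethoxyvinyl (acetyl anion) nucleophile. Adding the acyl carbon to the methyl ketone through a magnesium chelate with the C8 oxygen gives the syn (threo) C7/C8 diol, which is trans on ring A. The reverse order (methyl onto a C6-bearing ketone) would give the wrong isomer.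

C8–C8a. 16 is the ozonolysis product of isopropenyl carbinol 15. 15 is cut between C8 and C8a into methacrolein 13 and allenylzinc 14, made from propargylic mesylate 12 (Marshall–Tamaru propargylation). This one bond sets C8 and C8a (anti), brings in C4/C4a as the alkyne and C1 as CH2OSi. 12 has one stereocentre, set by transfer hydrogenation of ynone 10 (from 9).

Side chain. 8 is cut at C1'=C2' (cross-metathesis of allylic diol 5 with acrylamide 6, via 7). 5 is cut at C3'–CH3 (chelation-controlled methyl addition to enone 4, giving the anti C3'/C4' diol) and 4 at C2'–C3' (vinyl Grignard on Weinreb amide 3). C4' and C5' are those of hydroxy acid 2, from L-allo-isoleucine 1. The two chelation-controlled additions are used in complementary senses: methyl onto a C2'-bearing ketone gives anti, acyl carbon onto a methyl ketone gives syn.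

## Roads not taken

Alternative 1: the most obvious cut is C4–C4a plus O2–C3. Ring A enol triflate A1 would be coupled (Sonogashira) with enyne A2 to dienynone A3, and ring B closed by 6-endo-dig oxa-Michael addition of C1–OH. The triflate needs a cyclohexane-1,3-dione in which C8a–H is α to the C4a carbonyl and flanked by β-oxygens at C8 and C1, so epimerisation, β-elimination and aromatisation threaten every step before the coupling. Triflation must also distinguish the C4a and C6 oxygens, and ring A with its three stereocentres has to be finished before the union. The chosen plan keeps C8a propargylic until ring A forms and builds ring A from an acyclic chain by an isomerisation.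

Alternative 2: work from the aromatic oxidation level. 1H-Isochromene-6,8-diol A4 would be hydroxylated at C7 (oxidative dearomatisation, for example with Cu(MeCN)4PF6/sparteine/O2) to dione A5, then reduced at C8 by C7–OH-directed hydride delivery, with C8a settling by keto–enol equilibration. A5 is a vinylogous acid whose two keto tautomers place the isolated ketone either at C8 (C4a=C5) or at C6 (C4a=C8a, tetrasubstituted alkene, less hindered carbonyl). Both are α-ketols of C7, so reduction at C6 to the constitutional isomer is at least as likely. C8a would be set only by protonation, and the oxidant meets an electron-rich dienyl ether. The chosen plan fixes C8 and C8a by a reagent-controlled C–C bond formation.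

Alternative 3: cut C4a–C8a and O2–C1 together. The 1-oxadiene O2=C3–C4=C4a of allenyl diketone A6 would add to its C8a=C1 vinyl group in an intramolecular inverse-demand hetero-Diels–Alder reaction, closing both rings and setting C8a. The tether forces the electrophilic carbon terminus C4a onto the internal alkene carbon and oxygen onto the terminal CH2, against the polarity of an electron-poor oxadiene. Allenyl ketones also cycloisomerise readily to furans, and C8a would be controlled only by the allylic C8 ether. The chosen plan closes ring A with polarity-matched partners and sets C8a earlier.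

Key step: step 16

Assumption: Weinreb amide 9 is bought as such (otherwise two routine steps from methyl glycolate); 23 and 24 are written as 1,5-diketone tautomers, and their enol forms converge in step 17.

## Route

Step 1
Reactants: 1 L-allo-isoleucine, (2S,3R)-2-amino-3-methylpentanoic acid
Product: 2 (2S,3R)-2-hydroxy-3-methylpentanoic acid
Conditions: NaNO2, 1 M aq. H2SO4, 0 °C to rt
Reagents that add atoms: water, O
Why: Diazotisation of an α-amino acid and hydrolysis with net retention (double inversion through the α-lactone); C4' and C5' come from the chiral pool.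

Step 2
Reactants: 2 (2S,3R)-2-hydroxy-3-methylpentanoic acid
Product: 3 (2S,3R)-2-hydroxy-N-methoxy-N,3-dimethylpentanamide
Conditions: MeNHOMe·HCl, EDC·HCl, HOBt (cat.), N-methylmorpholine, CH2Cl2, 0 °C to rt
Reagents that add atoms: N,O-dimethylhydroxylamine hydrochloride, CNOC.Cl
Why: Carbodiimide amidation to the Weinreb amide; α-hydroxy acids are coupled this way without protection.

Step 3
Reactants: 3 (2S,3R)-2-hydroxy-N-methoxy-N,3-dimethylpentanamide
Product: 4 (4S,5R)-4-hydroxy-5-methylhept-1-en-3-one
Conditions: CH2=CHMgBr (3.2 equiv), THF, −78 to 0 °C; poured into cold 1 M aq. HCl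
Reagents that add atoms: vinylmagnesium bromide, C=C[Mg]Br
Why: Weinreb ketone synthesis; the first equivalent forms the magnesium alkoxide, the chelated tetrahedral adduct prevents over-addition, and the inverse acidic quench keeps the released amine from adding to the enone, which is used at once.

Step 4
Reactants: 4 (4S,5R)-4-hydroxy-5-methylhept-1-en-3-one
Product: 5 (3R,4S,5R)-3,5-dimethylhept-1-ene-3,4-diol
Conditions: MeMgBr (3 equiv), THF, −78 °C; aq. NH4Cl
Reagents that add atoms: methylmagnesium bromide, C[Mg]Br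
Why: Chelation-controlled (Cram chelate) 1,2-addition to the α-magnesioxy ketone; methyl enters from the C4'–H side of the five-membered chelate, which should give the anti C3'/C4' diol, R at C3'.

Step 5
Reactants: 5 (3R,4S,5R)-3,5-dimethylhept-1-ene-3,4-diol; 6 N-methoxy-N-methylprop-2-enamide
Product: 7 (2E,4R,5S,6R)-4,5-dihydroxy-N-methoxy-N,4,6-trimethyloct-2-enamide
Conditions: second-generation Hoveyda–Grubbs catalyst (5 mol%), 6 (3 equiv), CH2Cl2, 40 °C
Reagents that add atoms: none
Why: Olefin cross-metathesis of a free tertiary allylic alcohol with an electron-poor acrylamide; the E alkene should form under thermodynamic control.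

Step 6
Reactants: 7 (2E,4R,5S,6R)-4,5-dihydroxy-N-methoxy-N,4,6-trimethyloct-2-enamide
Product: 8 (2E,4R,5S,6R)-N-methoxy-N,4,6-trimethyl-4,5-bis[(triethylsilyl)oxy]oct-2-enamide
Conditions: TESOTf (2.5 equiv), 2,6-lutidine, CH2Cl2, −78 to 0 °C
Reagents that add atoms: triethylsilyl trifluoromethanesulfonate, CC[Si](CC)(CC)OS(=O)(=O)C(F)(F)F
Why: Silyl triflate with a hindered base silylates the secondary and the tertiary alcohol; triethylsilyl is chosen so that all silyl groups fall in one fluoride step at the end.

Step 7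
Reactants: 9 2-[(tert-butyldimethylsilyl)oxy]-N-methoxy-N-methylacetamide
Product: 10 1-[(tert-butyldimethylsilyl)oxy]-4-(trimethylsilyl)but-3-yn-2-one
Conditions: Me3SiC≡CH, n-BuLi, THF, −78 °C; then 9, −78 to 0 °C; aq. NH4Cl
Reagents that add atoms: ethynyltrimethylsilane, C#C[Si](C)(C)C
Why: Acylation of a lithium acetylide by a Weinreb amide stops at the ketone because of the stable chelate.

Step 8
Reactants: 10 1-[(tert-butyldimethylsilyl)oxy]-4-(trimethylsilyl)but-3-yn-2-one
Product: 11 (R)-1-[(tert-butyldimethylsilyl)oxy]-4-(trimethylsilyl)but-3-yn-2-ol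
Conditions: Ru(p-cymene)[(S,S)-TsNCH(Ph)CH(Ph)NH] (1 mol%), i-PrOH, rt
Reagents that add atoms: none
Why: Noyori asymmetric transfer hydrogenation of an alkynyl ketone; by analogy with alkynyl methyl ketones the (S,S) catalyst should give this carbinol (the descriptor is R because CH2OSi outranks the alkynyl group), and the antipodal catalyst is used if the sense proves opposite.

Step 9
Reactants: 11 (R)-1-[(tert-butyldimethylsilyl)oxy]-4-(trimethylsilyl)but-3-yn-2-ol
Product: 12 (R)-1-[(tert-butyldimethylsilyl)oxy]-4-(trimethylsilyl)but-3-yn-2-yl methanesulfonate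
Conditions: MsCl, Et3N, CH2Cl2, −78 to −40 °C; used crude
Reagents that add atoms: methanesulfonyl chloride, CS(=O)(=O)Cl
Why: Sulfonylation at oxygen with retention at carbon gives the propargylic electrophile for the next step.

Step 10
Reactants: 12 (R)-1-[(tert-butyldimethylsilyl)oxy]-4-(trimethylsilyl)but-3-yn-2-yl methanesulfonate; 13 methacrolein (2-methylprop-2-enal)
Product: 15 (3R,4S)-4-{[(tert-butyldimethylsilyl)oxy]methyl}-2-methyl-6-(trimethylsilyl)hex-1-en-5-yn-3-ol, via allenylzinc reagent 14 (not isolated)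
Conditions: Pd(OAc)2 (5 mol%), PPh3 (5 mol%), Et2Zn (3 equiv), 13 (1.3 equiv), THF, −78 to −20 °C; aq. NH4Cl
Reagents that add atoms: none
Why: Marshall–Tamaru propargylation: zerovalent palladium ionises the mesylate anti (SN2'), Et2Zn transmetallates to a configurationally defined allenylzinc, and this adds to the aldehyde through a cyclic SE2' transition state, which should give the anti homopropargylic alcohol with net inversion at C8a, so (R)-12 gives 8R,8aS.

Step 11
Reactants: 15 (3R,4S)-4-{[(tert-butyldimethylsilyl)oxy]methyl}-2-methyl-6-(trimethylsilyl)hex-1-en-5-yn-3-ol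
Product: 16 (3R,4S)-4-{[(tert-butyldimethylsilyl)oxy]methyl}-3-hydroxy-6-(trimethylsilyl)hex-5-yn-2-one
Conditions: O3, CH2Cl2/MeOH, −78 °C (indicator end point); Me2S, −78 °C to rt
Reagents that add atoms: ozone, [O-][O+]=O
Why: Ozonolysis; the electron-rich 1,1-disubstituted alkene reacts far faster than the silylated alkyne, and the α-hydroxy methyl ketone is kept away from base (enediol isomerisation) and used at once.

Step 12
Reactants: 16 (3R,4S)-4-{[(tert-butyldimethylsilyl)oxy]methyl}-3-hydroxy-6-(trimethylsilyl)hex-5-yn-2-one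
Product: 17 (3S,4R,5S)-5-{[(tert-butyldimethylsilyl)oxy]methyl}-2-ethoxy-3-methyl-7-(trimethylsilyl)hept-1-en-6-yne-3,4-diol
Conditions: ethyl vinyl ether, t-BuLi, THF, −78 to 0 °C; MgBr2·OEt2, −78 °C; then 16 (reagent 3 equiv), −78 to −40 °C; aq. NaHCO3
Reagents that add atoms: ethyl vinyl ether, C=COCC
Why: Chelation-controlled (Cram chelate) addition of an acyl anion equivalent: the magnesium alkoxide at C8 and the C7 carbonyl form a five-membered chelate and the nucleophile enters from the C8–H side, which should give the syn C7/C8 diol, S at C7; the enol ether masks the methyl ketone.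

Step 13
Reactants: 17 (3S,4R,5S)-5-{[(tert-butyldimethylsilyl)oxy]methyl}-2-ethoxy-3-methyl-7-(trimethylsilyl)hept-1-en-6-yne-3,4-diol
Product: 18 (3S,4R,5S)-5-{[(tert-butyldimethylsilyl)oxy]methyl}-2-ethoxy-3-methylhept-1-en-6-yne-3,4-diol
Conditions: K2CO3 (cat.), MeOH, 0 °C to rt
Reagents that add atoms: none
Why: Base-catalysed methanolysis of the alkynyl C–Si bond; silyl ether, diol and enol ether are inert to it.

Step 14
Reactants: 18 (3S,4R,5S)-5-{[(tert-butyldimethylsilyl)oxy]methyl}-2-ethoxy-3-methylhept-1-en-6-yne-3,4-diol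
Product: 19 (3S,4R,5S)-5-{[(tert-butyldimethylsilyl)oxy]methyl}-2-ethoxy-3-methyl-3,4-bis[(triethylsilyl)oxy]hept-1-en-6-yne
Conditions: TESOTf (2.5 equiv), 2,6-lutidine, CH2Cl2, −78 to 0 °C
Reagents that add atoms: triethylsilyl trifluoromethanesulfonate, CC[Si](CC)(CC)OS(=O)(=O)C(F)(F)F
Why: Silylation of the secondary and the tertiary alcohol under buffered conditions that leave the enol ether intact; the C7 oxygen must be capped so that it cannot add to the ynone in step 16.

Step 15
Reactants: 19 (3S,4R,5S)-5-{[(tert-butyldimethylsilyl)oxy]methyl}-2-ethoxy-3-methyl-3,4-bis[(triethylsilyl)oxy]hept-1-en-6-yne; 8 (2E,4R,5S,6R)-N-methoxy-N,4,6-trimethyl-4,5-bis[(triethylsilyl)oxy]oct-2-enamide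
Product: 22 (3S,4R,5S,9E,11R,12S,13R)-5-{[(tert-butyldimethylsilyl)oxy]methyl}-3,11,13-trimethyl-3,4,11,12-tetrakis[(triethylsilyl)oxy]pentadec-9-en-6-yne-2,8-dione, via lithium acetylide 20 (not isolated), via enol ether ynone 21 (not isolated)
Conditions: n-BuLi (1.05 equiv), THF, −78 °C; 8, −78 to −20 °C; 10% aq. citric acid, THF, 0 °C to rt
Reagents that add atoms: water, O
Why: Weinreb ketone synthesis with a lithium acetylide (1,2-addition, the β-carbon of the enamide being shielded by quaternary C3'); the mild aqueous acid collapses the chelate to the ynone and hydrolyses the 1-ethoxyvinyl ether to the methyl ketone while the silyl ethers remain.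

Step 16
Reactants: 22 (3S,4R,5S,9E,11R,12S,13R)-5-{[(tert-butyldimethylsilyl)oxy]methyl}-3,11,13-trimethyl-3,4,11,12-tetrakis[(triethylsilyl)oxy]pentadec-9-en-6-yne-2,8-dione
Product: 23 (4S,5R,6S)-4-{[(tert-butyldimethylsilyl)oxy]methyl}-3-[(3E,5R,6S,7R)-5,7-dimethyl-2-oxo-5,6-bis[(triethylsilyl)oxy]non-3-en-1-yl]-6-methyl-5,6-bis[(triethylsilyl)oxy]cyclohex-2-en-1-one
Conditions: LiHMDS (1.1 equiv), THF, −78 to −20 °C; AcOH quench
Reagents that add atoms: none
Why: The base forms the only possible enolate (C5 of the C6 methyl ketone; C7 is quaternary and the C3 ketone has no α-hydrogen), and its carbon adds to C4a, the β-carbon of the C3 alkynone; protonation of the allenolate at C4 and proton shifts give the vinylogous 1,3-diketonate, which the quench turns into 23. The closest known reaction type is the base-mediated intramolecular Michael addition of a ketone enolate to a tethered alkynone (an anionic Conia-ene-type carbocyclisation). Ring A closes in the 6-(enolexo)-exo-dig mode; ring B is not yet formed. No stereocentre is created: all six are carried in, and C8a, being propargylic, is not acidic before the closure. The step needs C-attack rather than O-attack of the enolate on C4a; O-attack gives a six-membered enol ether by a reversible oxa-Michael addition, whereas the C–C bond is irreversible, so the mixture should funnel to 23. Only C4a can be reached in a six-membered transition state, since attack at the C3 carbonyl or at C2' would need eight- and ten-membered rings. The product is held as its delocalised anion until the quench, which protects C8a–H and the C8 silyl ether from vinylogous β-elimination. Both geometries of the first-formed C4=C4a alkylidene lead to the same product.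

Step 17
Reactants: 23 (4S,5R,6S)-4-{[(tert-butyldimethylsilyl)oxy]methyl}-3-[(3E,5R,6S,7R)-5,7-dimethyl-2-oxo-5,6-bis[(triethylsilyl)oxy]non-3-en-1-yl]-6-methyl-5,6-bis[(triethylsilyl)oxy]cyclohex-2-en-1-one
Product: 25 (7S,8R,8aS)-3-[(1E,3R,4S,5R)-3,4-dihydroxy-3,5-dimethylhept-1-en-1-yl]-7,8-dihydroxy-7-methyl-1,7,8,8a-tetrahydro-6H-isochromen-6-one, via pentaol diketone 24 (not isolated)
Conditions: HF·pyridine, pyridine, THF, 0 °C to rt; then PPTS (cat.), 4 Å molecular sieves, CH2Cl2, rt if ring closure is incomplete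
Reagents that add atoms: none
Why: Fluoride desilylation, then acid-catalysed condensation of C1–OH with the C3 carbonyl of the vinylogous 1,3-diketone (hemiketal, dehydration) closes ring B as the doubly vinylogous ester; only the C1 hydroxyl can give a fused ring (C7–OH and C8–OH would give bridged enol ethers with bridgehead alkenes), and all tautomers of 24 converge.

## Compound list

1 | L-allo-isoleucine, (2S,3R)-2-amino-3-methylpentanoic acid | CC[C@@H](C)[C@H](N)C(=O)O | starting material
2 | (2S,3R)-2-hydroxy-3-methylpentanoic acid | CC[C@@H](C)[C@H](O)C(=O)O | intermediate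
3 | (2S,3R)-2-hydroxy-N-methoxy-N,3-dimethylpentanamide | CC[C@@H](C)[C@H](O)C(=O)N(C)OC | intermediate
4 | (4S,5R)-4-hydroxy-5-methylhept-1-en-3-one | CC[C@@H](C)[C@H](O)C(=O)C=C | intermediate
5 | (3R,4S,5R)-3,5-dimethylhept-1-ene-3,4-diol | CC[C@@H](C)[C@H](O)[C@](C)(O)C=C | intermediate
6 | N-methoxy-N-methylprop-2-enamide | C=CC(=O)N(C)OC | starting material
7 | (2E,4R,5S,6R)-4,5-dihydroxy-N-methoxy-N,4,6-trimethyloct-2-enamide | CC[C@@H](C)[C@H](O)[C@](C)(O)/C=C/C(=O)N(C)OC | intermediate
8 | (2E,4R,5S,6R)-N-methoxy-N,4,6-trimethyl-4,5-bis[(triethylsilyl)oxy]oct-2-enamide | CC[C@@H](C)[C@H](O[Si](CC)(CC)CC)[C@](C)(O[Si](CC)(CC)CC)/C=C/C(=O)N(C)OC | intermediate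
9 | 2-[(tert-butyldimethylsilyl)oxy]-N-methoxy-N-methylacetamide | CON(C)C(=O)CO[Si](C)(C)C(C)(C)C | starting material
10 | 1-[(tert-butyldimethylsilyl)oxy]-4-(trimethylsilyl)but-3-yn-2-one | C[Si](C)(C)C#CC(=O)CO[Si](C)(C)C(C)(C)C | intermediate
11 | (R)-1-[(tert-butyldimethylsilyl)oxy]-4-(trimethylsilyl)but-3-yn-2-ol | C[Si](C)(C)C#C[C@@H](O)CO[Si](C)(C)C(C)(C)C | intermediate
12 | (R)-1-[(tert-butyldimethylsilyl)oxy]-4-(trimethylsilyl)but-3-yn-2-yl methanesulfonate | C[Si](C)(C)C#C[C@@H](OS(C)(=O)=O)CO[Si](C)(C)C(C)(C)C | intermediate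
13 | methacrolein, 2-methylprop-2-enal | CC(=C)C=O | starting material
14 | ethyl{(aR)-4-[(tert-butyldimethylsilyl)oxy]-1-(trimethylsilyl)buta-1,2-dien-1-yl}zinc (allenylzinc reagent) | C[Si](C)(C)C([Zn]CC)=[C@@]=C([H])CO[Si](C)(C)C(C)(C)C | intermediate
15 | (3R,4S)-4-{[(tert-butyldimethylsilyl)oxy]methyl}-2-methyl-6-(trimethylsilyl)hex-1-en-5-yn-3-ol | C[Si](C)(C)C#C[C@@H](CO[Si](C)(C)C(C)(C)C)[C@@H](O)C(C)=C | intermediate
16 | (3R,4S)-4-{[(tert-butyldimethylsilyl)oxy]methyl}-3-hydroxy-6-(trimethylsilyl)hex-5-yn-2-one | C[Si](C)(C)C#C[C@@H](CO[Si](C)(C)C(C)(C)C)[C@@H](O)C(C)=O | intermediate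
17 | (3S,4R,5S)-5-{[(tert-butyldimethylsilyl)oxy]methyl}-2-ethoxy-3-methyl-7-(trimethylsilyl)hept-1-en-6-yne-3,4-diol | C[Si](C)(C)C#C[C@@H](CO[Si](C)(C)C(C)(C)C)[C@@H](O)[C@](C)(O)C(=C)OCC | intermediate
18 | (3S,4R,5S)-5-{[(tert-butyldimethylsilyl)oxy]methyl}-2-ethoxy-3-methylhept-1-en-6-yne-3,4-diol | C#C[C@@H](CO[Si](C)(C)C(C)(C)C)[C@@H](O)[C@](C)(O)C(=C)OCC | intermediate
19 | (3S,4R,5S)-5-{[(tert-butyldimethylsilyl)oxy]methyl}-2-ethoxy-3-methyl-3,4-bis[(triethylsilyl)oxy]hept-1-en-6-yne | C#C[C@@H](CO[Si](C)(C)C(C)(C)C)[C@@H](O[Si](CC)(CC)CC)[C@](C)(O[Si](CC)(CC)CC)C(=C)OCC | intermediate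
20 | lithium acetylide of 19 | [Li]C#C[C@@H](CO[Si](C)(C)C(C)(C)C)[C@@H](O[Si](CC)(CC)CC)[C@](C)(O[Si](CC)(CC)CC)C(=C)OCC | intermediate
21 | (3S,4R,5S,9E,11R,12S,13R)-5-{[(tert-butyldimethylsilyl)oxy]methyl}-2-ethoxy-3,11,13-trimethyl-3,4,11,12-tetrakis[(triethylsilyl)oxy]pentadeca-1,9-dien-6-yn-8-one | CC[C@@H](C)[C@H](O[Si](CC)(CC)CC)[C@](C)(O[Si](CC)(CC)CC)/C=C/C(=O)C#C[C@@H](CO[Si](C)(C)C(C)(C)C)[C@@H](O[Si](CC)(CC)CC)[C@](C)(O[Si](CC)(CC)CC)C(=C)OCC | intermediate
22 | (3S,4R,5S,9E,11R,12S,13R)-5-{[(tert-butyldimethylsilyl)oxy]methyl}-3,11,13-trimethyl-3,4,11,12-tetrakis[(triethylsilyl)oxy]pentadec-9-en-6-yne-2,8-dione | CC[C@@H](C)[C@H](O[Si](CC)(CC)CC)[C@](C)(O[Si](CC)(CC)CC)/C=C/C(=O)C#C[C@@H](CO[Si](C)(C)C(C)(C)C)[C@@H](O[Si](CC)(CC)CC)[C@](C)(O[Si](CC)(CC)CC)C(C)=O | intermediate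
23 | (4S,5R,6S)-4-{[(tert-butyldimethylsilyl)oxy]methyl}-3-[(3E,5R,6S,7R)-5,7-dimethyl-2-oxo-5,6-bis[(triethylsilyl)oxy]non-3-en-1-yl]-6-methyl-5,6-bis[(triethylsilyl)oxy]cyclohex-2-en-1-one | CC[C@@H](C)[C@H](O[Si](CC)(CC)CC)[C@](C)(O[Si](CC)(CC)CC)/C=C/C(=O)CC1=CC(=O)[C@@](C)(O[Si](CC)(CC)CC)[C@H](O[Si](CC)(CC)CC)[C@@H]1CO[Si](C)(C)C(C)(C)C | intermediate
24 | (4S,5R,6S)-3-[(3E,5R,6S,7R)-5,6-dihydroxy-5,7-dimethyl-2-oxonon-3-en-1-yl]-5,6-dihydroxy-4-(hydroxymethyl)-6-methylcyclohex-2-en-1-one | CC[C@@H](C)[C@H](O)[C@](C)(O)/C=C/C(=O)CC1=CC(=O)[C@@](C)(O)[C@H](O)[C@@H]1CO | intermediate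
25 | (7S,8R,8aS)-3-[(1E,3R,4S,5R)-3,4-dihydroxy-3,5-dimethylhept-1-en-1-yl]-7,8-dihydroxy-7-methyl-1,7,8,8a-tetrahydro-6H-isochromen-6-one | CC[C@@H](C)[C@H](O)[C@](C)(O)/C=C/C1=CC2=CC(=O)[C@@](C)(O)[C@H](O)[C@@H]2CO1 | target

## Step count and least certain steps

Total: 17 steps. Longest linear sequence: 11 steps (steps 7 to 17, from 9). The side-chain branch (steps 1 to 6, from 1) joins in step 15.

Step 16 (key step). Most likely failure: addition through oxygen (the enolate oxygen closing a six-membered enol ether on C4a) or conjugate addition of the amide base to the very electrophilic ynone, because the carbon nucleophile is a hindered α-silyloxy ketone enolate. Fallback, from 22 back to 23: the methyl ketone is turned with TBSOTf/Et3N into tert-butyldimethylsilyl enol ether F1. Ring A is then closed under neutral conditions by π-acid-catalysed 6-exo-dig carbocyclisation of the silyl enol ether onto the alkyne ((Ph3P)AuNTf2, wet CH2Cl2; a Conia-ene-type reaction of silyl enol ethers). Protodeauration and loss of the silyl group should give 23.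

Step 10. Most likely failure: 1,4-elimination of silyloxide from allenylzinc 14 (the zinc-bearing carbon and CH2OSi are 1,4-related), or erosion of anti selectivity with a small enal. Fallback, from 13 back to 18: anti-selective allylboration of 13 with pinacol (E)-[4-(tert-butyldimethylsilyloxy)but-2-en-1-yl]boronate under chiral phosphoric acid catalysis should give homoallylic alcohol F2. Ozonolysis of both alkenes gives keto aldehyde F3. Its aldehyde alone is homologated with the Ohira–Bestmann reagent (K2CO3, MeOH) to alkynyl hydroxy ketone F4. The chelation-controlled 1-ethoxyvinyl addition of step 12 then gives 18 directly.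

Step 5. Most likely failure: slow metathesis at the fully substituted allylic carbon with catalyst decay, possibly made worse by chelation of the ruthenium carbene by the Weinreb amide. Fallback, from 5 back to 8: bis-silylation of 5 (TESOTf, 2,6-lutidine) to alkene F5, ozonolysis to the non-enolisable aldehyde F6, and Horner–Wadsworth–Emmons olefination with diethyl {2-[methoxy(methyl)amino]-2-oxoethyl}phosphonate (NaH, THF) should give 8.

Step 17. Most likely failure: acid-promoted loss of the C8 hydroxyl followed by dienone–phenol aromatisation, or ionisation at C3', because removal of five silyl groups and ring closure are asked of one acidic medium. Fallback, from 23 back to 25: desilylation with buffered fluoride (TBAF/AcOH, THF) and isolation of 24. Ring B is then closed under neutral conditions by intramolecular Mitsunobu O-alkylation (PPh3, DIAD, THF, 0 °C) of the acidic vinylogous diketone enol by the primary C1 alcohol; the ring oxygen then comes from the C3 carbonyl. This fallback makes no new compound (F0).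

## Further compounds

F1 | step 16 | (3S,4R,5S,9E,11R,12S,13R)-2-[(tert-butyldimethylsilyl)oxy]-5-{[(tert-butyldimethylsilyl)oxy]methyl}-3,11,13-trimethyl-3,4,11,12-tetrakis[(triethylsilyl)oxy]pentadeca-1,9-dien-6-yn-8-one | CC[C@@H](C)[C@H](O[Si](CC)(CC)CC)[C@](C)(O[Si](CC)(CC)CC)/C=C/C(=O)C#C[C@@H](CO[Si](C)(C)C(C)(C)C)[C@@H](O[Si](CC)(CC)CC)[C@](C)(O[Si](CC)(CC)CC)C(=C)O[Si](C)(C)C(C)(C)C
F2 | step 10 | (3R,4S)-4-{[(tert-butyldimethylsilyl)oxy]methyl}-2-methylhexa-1,5-dien-3-ol | C=C[C@@H](CO[Si](C)(C)C(C)(C)C)[C@@H](O)C(C)=C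
F3 | step 10 | (2S,3R)-2-{[(tert-butyldimethylsilyl)oxy]methyl}-3-hydroxy-4-oxopentanal | O=C[C@@H](CO[Si](C)(C)C(C)(C)C)[C@@H](O)C(C)=O
F4 | step 10 | (3R,4S)-4-{[(tert-butyldimethylsilyl)oxy]methyl}-3-hydroxyhex-5-yn-2-one | C#C[C@@H](CO[Si](C)(C)C(C)(C)C)[C@@H](O)C(C)=O
F5 | step 5 | (3R,4S,5R)-3,5-dimethyl-3,4-bis[(triethylsilyl)oxy]hept-1-ene | CC[C@@H](C)[C@H](O[Si](CC)(CC)CC)[C@](C)(O[Si](CC)(CC)CC)C=C
F6 | step 5 | (2S,3S,4R)-2,4-dimethyl-2,3-bis[(triethylsilyl)oxy]hexanal | CC[C@@H](C)[C@H](O[Si](CC)(CC)CC)[C@](C)(O[Si](CC)(CC)CC)C=O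
F0 | step 17 | none | none
A1 | alternative 1 | (4S,5R,6S)-6-{[(tert-butyldimethylsilyl)oxy]methyl}-4-methyl-3-oxo-4,5-bis[(triethylsilyl)oxy]cyclohex-1-en-1-yl trifluoromethanesulfonate | O=C1C=C(OS(=O)(=O)C(F)(F)F)[C@@H](CO[Si](C)(C)C(C)(C)C)[C@@H](O[Si](CC)(CC)CC)[C@]1(C)O[Si](CC)(CC)CC
A2 | alternative 1 | (3E,5R,6S,7R)-5,7-dimethyl-5,6-bis[(triethylsilyl)oxy]non-3-en-1-yne | CC[C@@H](C)[C@H](O[Si](CC)(CC)CC)[C@](C)(O[Si](CC)(CC)CC)/C=C/C#C
A3 | alternative 1 | (4S,5R,6S)-3-{(3E,5R,6S,7R)-5,7-dimethyl-5,6-bis[(triethylsilyl)oxy]non-3-en-1-yn-1-yl}-4-(hydroxymethyl)-6-methyl-5,6-bis[(triethylsilyl)oxy]cyclohex-2-en-1-one | CC[C@@H](C)[C@H](O[Si](CC)(CC)CC)[C@](C)(O[Si](CC)(CC)CC)/C=C/C#CC1=CC(=O)[C@@](C)(O[Si](CC)(CC)CC)[C@H](O[Si](CC)(CC)CC)[C@@H]1CO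
A4 | alternative 2 | 3-[(1E,3R,4S,5R)-3,4-dihydroxy-3,5-dimethylhept-1-en-1-yl]-7-methyl-1H-isochromene-6,8-diol | CC[C@@H](C)[C@H](O)[C@](C)(O)/C=C/C1=Cc2cc(O)c(C)c(O)c2CO1
A5 | alternative 2 | 3-[(1E,3R,4S,5R)-3,4-dihydroxy-3,5-dimethylhept-1-en-1-yl]-7-hydroxy-7-methyl-1,8a-dihydro-6H-isochromene-6,8(7H)-dione (C7 as in 25, C8a labile) | CC[C@@H](C)[C@H](O)[C@](C)(O)/C=C/C1=CC2=CC(=O)[C@@](C)(O)C(=O)C2CO1
A6 | alternative 3 | (3R,4S,10E,12R,13S,14R)-4,12,14-trimethyl-3,4,12,13-tetrakis[(triethylsilyl)oxy]hexadeca-1,6,7,10-tetraene-5,9-dione (allene axis undefined) | CC[C@@H](C)[C@H](O[Si](CC)(CC)CC)[C@](C)(O[Si](CC)(CC)CC)/C=C/C(=O)C=C=CC(=O)[C@@](C)(O[Si](CC)(CC)CC)[C@H](O[Si](CC)(CC)CC)C=C
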